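**Plan**
- Cuts: first the bond between the side-chain ketone carbon and the diyne (made as aldehyde plus diynyl anion, then oxidised), then both exocyclic bonds at the quaternary C3 of the chromane-2,4-dione: C3–CH2 of the oxoalkyl arm and C3–C1' of the farnesyl group.
- Enabling feature: C3 lies between the lactone carbonyl C2 and the ketone C4 of the benzopyran bicycle. It is C3 of 4-hydroxycoumarin, a carbon that can act twice as a nucleophile, so both arms can arrive as electrophiles (acrolein and a π-farnesyl palladium complex).
- Forward: no ring is made, the bicycle being bought as 4-hydroxycoumarin. One flask joins coumarin, acrolein and farnesyl carbonate to aldehyde 6. The C14 diyne arm (from dec-2-yn-1-ol and bis-silylbutadiyne) is then added as its lithium acetylide, the new carbinol is oxidised and the silyl ether removed.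
- Stereochemistry: C3 (S) from the chiral diphosphine on palladium in the allylation; the carbinol (S) from a zinc–ProPhenol alkynylation of (Z)-dec-2-enal; the Z-alkene from Lindlar reduction; the E,E-alkenes from farnesol.

Key step: step 2

Assumption: the ligand antipodes written in steps 2 and 6 are those expected to give the (S) centres (in step 6, alkynyl delivery to the Re face of the enal); the sense of induction is to be confirmed on the first batch and, were it opposite, the mirror-image ligand (both are commercial) would be used with nothing else changed.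

**Route**

Step 1
Reactants: 1 (2E,6E)-farnesol
Product: 2 tert-butyl (2E,6E)-3,7,11-trimethyldodeca-2,6,10-trien-1-yl carbonate
Conditions: Boc2O, n-Bu4NHSO4 (cat.), 30% aq. NaOH, CH2Cl2, 0 °C to rt
Reagents that add atoms: di-tert-butyl dicarbonate, CC(C)(C)OC(=O)OC(=O)OC(C)(C)C
Why: Phase-transfer O-acylation (carbonate formation) of the primary allylic alcohol is routine for allylic tert-butyl carbonates and touches neither the trisubstituted alkenes nor their E geometry.

Step 2
Reactants: 3 4-hydroxycoumarin; 4 acrolein; 2 tert-butyl (2E,6E)-farnesyl carbonate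
Product: 6 3-[(3S)-2,4-dioxo-3-[(2E,6E)-3,7,11-trimethyldodeca-2,6,10-trien-1-yl]-3,4-dihydro-2H-chromen-3-yl]propanal, via pyranocoumarin lactol 5 (not isolated)
Conditions: 3, 4 (1.05 equiv), Et3N (10 mol %), THF, 0 °C to rt; volatiles removed in vacuo; then 2 (1.2 equiv), Pd2(dba)3·CHCl3 (2.5 mol %), (R,R)-DACH-phenyl diphosphine N,N'-[(1R,2R)-cyclohexane-1,2-diyl]bis[2-(diphenylphosphino)benzamide] (7.5 mol %), degassed CH2Cl2, 0 °C to rt
Reagents that add atoms: none
Why: Proposed new method: Et3N-catalysed Michael addition of C3 of the vinylogous acid 3 to acrolein should give the 3-(3-oxopropyl) enol, which rests as lactol 5 and is thereby shielded from a second addition; after the volatiles are stripped, zerovalent palladium bearing the chiral diphosphine ionises carbonate 2 with loss of CO2, the tert-butoxide released opens 5 to the stabilised enolate, and this attacks the π-farnesyl complex at its CH2 terminus on the face away from the metal, so that the C3–CH2 and C3–C1' bonds are both made in one flask. The closest known reactions are the Michael addition of 4-hydroxycoumarins to enals, the Tsuji–Trost C3-allylation of 4-hydroxycoumarins and the palladium-catalysed asymmetric allylic alkylation of α-substituted cyclic β-keto esters to quaternary carbons; their one-flask union and the enantioselective version on this β-keto lactone are untested. No ring is closed, since the benzopyran bicycle is present from the start. The (S) centre at C3 is to be set by the ligand, whose chiral pocket must tell apart the two faces of a planar enolate that carries the fused benzo ring on its C4 side and only the ring oxygen on its C2 side. C- over O-allylation is secured because O-allyl ethers of this acidic enol re-ionise under zerovalent palladium and drain to the C-allylated dione, and linear over branched attack because a fully substituted nucleophile cannot reach the trisubstituted allyl terminus. The 2E geometry should survive because the syn π-allyl complex is captured faster than it isomerises through the tertiary σ-allyl form.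

Step 3
Reactants: 7 dec-2-yn-1-ol
Product: 8 (Z)-dec-2-en-1-ol
Conditions: H2 (1 atm), Lindlar catalyst (Pd on CaCO3 poisoned with Pb(OAc)2), quinoline, EtOAc, rt
Reagents that add atoms: none
Why: Lindlar semihydrogenation adds both hydrogens from the catalyst surface to one face of the alkyne, so the Z-alkene is formed and quinoline suppresses over-reduction.

Step 4
Reactants: 8 (Z)-dec-2-en-1-ol
Product: 9 (Z)-dec-2-enal
Conditions: Dess–Martin periodinane, NaHCO3, CH2Cl2, 0 °C; used at once
Reagents that add atoms: none
Why: Dess–Martin oxidation under NaHCO3 buffer is neutral and fast, which is why it converts Z-allylic alcohols into Z-enals without isomerisation when the aldehyde is used immediately.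

Step 5
Reactants: 10 1,4-bis(trimethylsilyl)buta-1,3-diyne
Product: 12 buta-1,3-diynyl(trimethyl)silane, via lithium silylbutadiynide 11 (not isolated)
Conditions: MeLi·LiBr (1.0 equiv), Et2O, 0 °C to rt; then aq. NH4Cl, 0 °C; kept as a dried toluene solution
Reagents that add atoms: none
Why: Monodesilylation by attack of methyllithium at silicon releases one acetylide, and the anionic product resists a second attack, so protonation gives the mono-silyl diyne.

Step 6
Reactants: 9 (Z)-dec-2-enal; 12 buta-1,3-diynyl(trimethyl)silane
Product: 14 (5S,6Z)-1-(trimethylsilyl)tetradec-6-ene-1,3-diyn-5-ol, via methylzinc diynide 13 (not isolated)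
Conditions: 12 (2 equiv), Me2Zn (3 equiv), (S,S)-ProPhenol (20 mol %), Ph3P=O (40 mol %), toluene, 0 °C, 1 h; then 9, 4 °C; aq. NH4Cl
Reagents that add atoms: none
Why: Catalytic asymmetric alkynylation of an aldehyde with a zinc acetylide, in which the dinuclear zinc–ProPhenol complex holds the enal and the diynyl group on neighbouring zinc atoms and should deliver the diynyl group to the Re face to give the (S)-carbinol under conditions mild enough to keep the Z-alkene.

Step 7
Reactants: 14 (5S,6Z)-1-(trimethylsilyl)tetradec-6-ene-1,3-diyn-5-ol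
Product: 15 tert-butyl(dimethyl){[(5S,6Z)-1-(trimethylsilyl)tetradec-6-ene-1,3-diyn-5-yl]oxy}silane
Conditions: TBSCl, imidazole, DMF, 0 °C to rt
Reagents that add atoms: tert-butyldimethylsilyl chloride, CC(C)(C)[Si](C)(C)Cl
Why: Imidazole-promoted O-silylation of the secondary alcohol breaks no bond at the stereocentre, so the (S) configuration is carried over.

Step 8
Reactants: 15 tert-butyl(dimethyl){[(5S,6Z)-1-(trimethylsilyl)tetradec-6-ene-1,3-diyn-5-yl]oxy}silane
Product: 16 tert-butyl(dimethyl){[(5S,6Z)-tetradec-6-ene-1,3-diyn-5-yl]oxy}silane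
Conditions: K2CO3 (0.2 equiv), MeOH–THF, 0 °C; used at once as a solution
Reagents that add atoms: none
Why: Methoxide-mediated protodesilylation cleaves only the C(sp)–Si bond, since an acetylide leaves silicon far more readily than the alkoxide of the hindered silyl ether.

Step 9
Reactants: 16 tert-butyl(dimethyl){[(5S,6Z)-tetradec-6-ene-1,3-diyn-5-yl]oxy}silane; 6 3-[(3S)-3-farnesyl-2,4-dioxochroman-3-yl]propanal
Product: 18 (3S)-3-[(8S,9Z)-8-{[tert-butyl(dimethyl)silyl]oxy}-3-hydroxyheptadec-9-ene-4,6-diyn-1-yl]-3-[(2E,6E)-3,7,11-trimethyldodeca-2,6,10-trien-1-yl]chromane-2,4-dione (both epimers at the new carbinol), via lithium diynide 17 (not isolated)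
Conditions: 16 (1.15 equiv), n-BuLi (1.05 equiv), THF, −78 °C; cannulated into 6, THF, −78 °C, 20 min; AcOH in THF, −78 °C
Reagents that add atoms: none
Why: 1,2-Addition of a lithium acetylide to an aldehyde, in which at −78 °C the unhindered aldehyde should be attacked far faster than the ketone and aryl lactone carbonyls beside the quaternary carbon, the cold acetic acid quench protonates the alkoxide before it can open the lactone, and the uncontrolled new carbinol is removed in step 10.

Step 10
Reactants: 18 propargylic alcohol (both epimers)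
Product: 19 (3S)-3-[(8S,9Z)-8-{[tert-butyl(dimethyl)silyl]oxy}-3-oxoheptadec-9-ene-4,6-diyn-1-yl]-3-[(2E,6E)-3,7,11-trimethyldodeca-2,6,10-trien-1-yl]chromane-2,4-dione
Conditions: Dess–Martin periodinane, NaHCO3, CH2Cl2, 0 °C; crude 18 used directly
Reagents that add atoms: none
Why: Dess–Martin oxidation turns the secondary propargylic alcohol into the ynone under buffered neutral conditions that leave the silyl ether, the alkenes and the base-sensitive dione alone, and both epimers of 18 converge on one compound.

Step 11
Reactants: 19 silyl-protected diynone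
Product: 20 (3S)-3-[(8S,9Z)-8-hydroxy-3-oxoheptadec-9-ene-4,6-diyn-1-yl]-3-[(2E,6E)-3,7,11-trimethyldodeca-2,6,10-trien-1-yl]chromane-2,4-dione (CNP0346147.1)
Conditions: HF·pyridine, pyridine, THF, 0 °C to rt
Reagents that add atoms: none
Why: Fluoride-mediated desilylation under weakly acidic conditions breaks only the Si–O bond, so the (S)-carbinol is retained and the basic conditions that would open the lactone, add to the diynone or reverse the Michael addition are avoided.

**Compound list**

1 | (2E,6E)-farnesol | OC/C=C(\C)CC/C=C(\C)CCC=C(C)C | starting material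
2 | tert-butyl (2E,6E)-3,7,11-trimethyldodeca-2,6,10-trien-1-yl carbonate | CC(C)(C)OC(=O)OC/C=C(\C)CC/C=C(\C)CCC=C(C)C | intermediate
3 | 4-hydroxycoumarin | O=c1cc(O)c2ccccc2o1 | starting material
4 | acrolein | C=CC=O | starting material
5 | 2-hydroxy-3,4-dihydro-2H,5H-pyrano[3,2-c]chromen-5-one (lactol of the Michael adduct, formed in the flask) | O=c1oc2ccccc2c2OC(O)CCc12 | intermediate
6 | 3-[(3S)-2,4-dioxo-3-[(2E,6E)-3,7,11-trimethyldodeca-2,6,10-trien-1-yl]-3,4-dihydro-2H-chromen-3-yl]propanal | O=CCC[C@@]1(C/C=C(\C)CC/C=C(\C)CCC=C(C)C)C(=O)Oc2ccccc2C1=O | intermediate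
7 | dec-2-yn-1-ol | CCCCCCCC#CCO | starting material
8 | (Z)-dec-2-en-1-ol | CCCCCCC/C=C\CO | intermediate
9 | (Z)-dec-2-enal | CCCCCCC/C=C\C=O | intermediate
10 | 1,4-bis(trimethylsilyl)buta-1,3-diyne | C[Si](C)(C)C#CC#C[Si](C)(C)C | starting material
11 | lithium 4-(trimethylsilyl)buta-1,3-diyn-1-ide (formed in the flask) | [Li]C#CC#C[Si](C)(C)C | intermediate
12 | buta-1,3-diynyl(trimethyl)silane | C#CC#C[Si](C)(C)C | intermediate
13 | methyl[4-(trimethylsilyl)buta-1,3-diyn-1-yl]zinc (formed in the flask) | C[Zn]C#CC#C[Si](C)(C)C | intermediate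
14 | (5S,6Z)-1-(trimethylsilyl)tetradec-6-ene-1,3-diyn-5-ol | CCCCCCC/C=C\[C@H](O)C#CC#C[Si](C)(C)C | intermediate
15 | tert-butyl(dimethyl){[(5S,6Z)-1-(trimethylsilyl)tetradec-6-ene-1,3-diyn-5-yl]oxy}silane | CCCCCCC/C=C\[C@H](O[Si](C)(C)C(C)(C)C)C#CC#C[Si](C)(C)C | intermediate
16 | tert-butyl(dimethyl){[(5S,6Z)-tetradec-6-ene-1,3-diyn-5-yl]oxy}silane | CCCCCCC/C=C\[C@H](O[Si](C)(C)C(C)(C)C)C#CC#C | intermediate
17 | lithium acetylide of 16 (formed in the flask) | CCCCCCC/C=C\[C@H](O[Si](C)(C)C(C)(C)C)C#CC#C[Li] | intermediate
18 | (3S)-3-[(8S,9Z)-8-{[tert-butyl(dimethyl)silyl]oxy}-3-hydroxyheptadec-9-ene-4,6-diyn-1-yl]-3-[(2E,6E)-farnesyl]chromane-2,4-dione, both epimers at the side-chain C3 carbinol | CCCCCCC/C=C\[C@H](O[Si](C)(C)C(C)(C)C)C#CC#CC(O)CC[C@@]1(C/C=C(\C)CC/C=C(\C)CCC=C(C)C)C(=O)Oc2ccccc2C1=O | intermediate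
19 | (3S)-3-[(8S,9Z)-8-{[tert-butyl(dimethyl)silyl]oxy}-3-oxoheptadec-9-ene-4,6-diyn-1-yl]-3-[(2E,6E)-farnesyl]chromane-2,4-dione | CCCCCCC/C=C\[C@H](O[Si](C)(C)C(C)(C)C)C#CC#CC(=O)CC[C@@]1(C/C=C(\C)CC/C=C(\C)CCC=C(C)C)C(=O)Oc2ccccc2C1=O | intermediate
20 | (3S)-3-[(8S,9Z)-8-hydroxy-3-oxoheptadec-9-ene-4,6-diyn-1-yl]-3-[(2E,6E)-3,7,11-trimethyldodeca-2,6,10-trien-1-yl]chromane-2,4-dione | CCCCCCC/C=C\[C@H](O)C#CC#CC(=O)CC[C@@]1(C/C=C(\C)CC/C=C(\C)CCC=C(C)C)C(=O)Oc2ccccc2C1=O | target

**Step count and risks**

Total steps: 11. Longest linear sequence: 8 steps (steps 3, 4, 6, 7, 8, 9, 10, 11, from dec-2-yn-1-ol).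

1. Step 2 (Proposed new method).
   - What may go wrong: poor enantiofacial discrimination at the coumarin enolate; competing O-allylation or branched attack; scrambling of the 2E-alkene through σ-allyl isomerisation; re-ionisation of the C3–allyl bond of the very acidic dione, eroding the enantiomeric purity; inhibition of the palladium catalyst by residual acrolein; a second Michael addition.
   - Fallback (known chemistry): it sets out from 3 and reverses the order of the two bond formations. Tsuji–Trost C3-allylation of excess 3 with carbonate 2 (Pd(PPh3)4, THF, rt) should give ferulenol F1. Conjugate addition of F1 to acrolein 4 in CH2Cl2 at low temperature under a 6'-hydroxy cinchona alkaloid bifunctional catalyst then creates the quaternary centre. This is the established way to make such centres from α-substituted cyclic β-dicarbonyl compounds and acrolein, and the quinine- and quinidine-derived catalysts give access to either antipode. The fallback comes back to the route at aldehyde 6.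

2. Step 9.
   - What may go wrong: attack of the acetylide, or of the newly formed alkoxide, on the aryl lactone (translactonisation with opening of the bicycle); base-induced retro-Michael loss of the arm; hemiketal formation with the C4 ketone that slows step 10.
   - Fallback: it sets out from 6 and avoids any alkoxide by forming the ynone at the acid oxidation level. Pinnick oxidation (NaClO2, NaH2PO4, 2-methyl-2-butene, t-BuOH–H2O) gives carboxylic acid F2. Neutral chlorination with 1-chloro-N,N,2-trimethylpropenylamine in CH2Cl2 gives acid chloride F3. Acyl Sonogashira coupling of F3 with diyne 16 (PdCl2(PPh3)2, CuI, Et3N, THF, rt) gives the ynone directly. The fallback comes back at 19 and bypasses 18.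

3. Step 6.
   - What may go wrong: Z-to-E isomerisation of the enal under the Lewis acidic zinc conditions, or insufficient enantioselectivity with a cis-substituted enal.
   - Fallback: it sets out from 9 and replaces catalysis by resolution. Lithium diynide 11 (taken before the quench of step 5) is added to 9 in THF at −78 °C to give racemic diynol F4. Esterification with (S)-O-methylmandelic acid (DCC, cat. DMAP, CH2Cl2, 0 °C) and chromatographic separation of the diastereomers give the (5S)-configured ester F5. Reductive cleavage with i-Bu2AlH in CH2Cl2 at −78 °C releases the alcohol. The fallback comes back at 14.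

Further compounds
F1 | step 2 | ferulenol, 4-hydroxy-3-[(2E,6E)-3,7,11-trimethyldodeca-2,6,10-trien-1-yl]-2H-chromen-2-one | O=c1oc2ccccc2c(O)c1C/C=C(\C)CC/C=C(\C)CCC=C(C)C
F2 | step 9 | 3-[(3S)-2,4-dioxo-3-[(2E,6E)-3,7,11-trimethyldodeca-2,6,10-trien-1-yl]-3,4-dihydro-2H-chromen-3-yl]propanoic acid | OC(=O)CC[C@@]1(C/C=C(\C)CC/C=C(\C)CCC=C(C)C)C(=O)Oc2ccccc2C1=O
F3 | step 9 | 3-[(3S)-2,4-dioxo-3-[(2E,6E)-3,7,11-trimethyldodeca-2,6,10-trien-1-yl]-3,4-dihydro-2H-chromen-3-yl]propanoyl chloride | ClC(=O)CC[C@@]1(C/C=C(\C)CC/C=C(\C)CCC=C(C)C)C(=O)Oc2ccccc2C1=O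
F4 | step 6 | racemic (6Z)-1-(trimethylsilyl)tetradec-6-ene-1,3-diyn-5-ol | CCCCCCC/C=C\C(O)C#CC#C[Si](C)(C)C
F5 | step 6 | (5S,6Z)-1-(trimethylsilyl)tetradec-6-ene-1,3-diyn-5-yl (2S)-2-methoxy-2-phenylacetate | CCCCCCC/C=C\[C@H](OC(=O)[C@@H](OC)c1ccccc1)C#CC#C[Si](C)(C)C
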